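**Strategy.** Ring B is disconnected across C2–C3 and C1–C8a, so that C1–C2 enters as a two-carbon ketene equivalent and ring A carries only a C4–C3 acetaldehyde arm. In one Lewis-acid operation 2-methylidene-1,3-dithiane opens a chiral (4R,6R)-dioxane acetal at C3 with inversion (C2–C3, sets 3R), and the resulting dithianylium ion at C1 closes on C8a (C1–C8a). The step exploits the β-oxygenated ketone pattern C1(=O)–C2–C3(O) of ring B and the position of C8a ortho to the C8 oxygen of ring A. A bromine at C5 blocks the para position and later carries the pyranone (ring C). The precursor is a bromoanisole bearing a dioxanylmethyl group.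

Key step: step 6

Remark: atoms are numbered as in the tetralone core (C1 carbonyl carbon, C2, C3 carbinol carbon, C4, C4a, C5 to C8, C8a); ring A is the benzene ring, ring B the cyclohexanone ring, ring C the pyranone.

Step 1
Reactants: 1 1-bromo-3-iodo-5-methoxybenzene; 2 (3-methylbutyl)zinc bromide
Product: 3 1-bromo-3-methoxy-5-(3-methylbutyl)benzene
Conditions: PdCl2(dppf) (3 mol %), THF, 25–40 °C
Reagents that add atoms: none
Why: Negishi coupling; oxidative addition of zerovalent palladium to C–I is much faster than to C–Br, so only the iodide should be alkylated.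

Step 2
Reactants: 3 1-bromo-3-methoxy-5-(3-methylbutyl)benzene; 4 (E)-2-(2-ethoxyethenyl)-4,4,5,5-tetramethyl-1,3,2-dioxaborolane
Product: 5 1-[(E)-2-ethoxyethenyl]-3-methoxy-5-(3-methylbutyl)benzene
Conditions: Pd(PPh3)4 (3 mol %), K3PO4, dioxane/H2O, 80 °C
Reagents that add atoms: none
Why: Suzuki–Miyaura coupling of the aryl bromide installs the C4–C3 arm as an enol ether, a masked arylacetaldehyde.

Step 3
Reactants: 5 1-[(E)-2-ethoxyethenyl]-3-methoxy-5-(3-methylbutyl)benzene; 6 (2R,4R)-pentane-2,4-diol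
Product: 7 (4R,6R)-2-{[3-methoxy-5-(3-methylbutyl)phenyl]methyl}-4,6-dimethyl-1,3-dioxane
Conditions: PPTS (cat.), CH2Cl2, 25 °C
Reagents that add atoms: none
Why: acid-catalysed transacetalisation, in which C-protonation of the enol ether gives an oxocarbenium ion at C3 that the diol traps with loss of ethanol; the acetal carbon is no stereocentre because the diol is twofold-symmetric.

Step 4
Reactants: 7 (4R,6R)-2-{[3-methoxy-5-(3-methylbutyl)phenyl]methyl}-4,6-dimethyl-1,3-dioxane
Product: 8 (4R,6R)-2-{[2-bromo-5-methoxy-3-(3-methylbutyl)phenyl]methyl}-4,6-dimethyl-1,3-dioxane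
Conditions: NBS, MeCN, 0 to 25 °C, dark
Reagents that add atoms: N-bromosuccinimide, O=C1CCC(=O)N1Br
Why: electrophilic aromatic bromination, expected para to the methoxy group (C5) as for 3,5-dialkylanisoles; the bromine blocks C5 for step 6 and is the later handle for ring C.

Step 5
Reactants: 9 2-(trimethylsilyl)-1,3-dithiane
Product: 10 2-methylidene-1,3-dithiane
Conditions: n-BuLi, THF, −78 to 0 °C; then CH2O (gas from cracked paraformaldehyde), −78 to 25 °C
Reagents that add atoms: formaldehyde, C=O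
Why: Peterson olefination of the lithiated silyl dithiane with formaldehyde should give the ketene dithioacetal, which is used at once because it is acid-sensitive.

Step 6
Reactants: 8 (4R,6R)-2-{[2-bromo-5-methoxy-3-(3-methylbutyl)phenyl]methyl}-4,6-dimethyl-1,3-dioxane; 10 2-methylidene-1,3-dithiane
Product: 12 (2R,4R)-4-{[(3'R)-5'-bromo-8'-methoxy-6'-(3-methylbutyl)-3',4'-dihydro-2'H-spiro[1,3-dithiane-2,1'-naphthalen]-3'-yl]oxy}pentan-2-ol, via dithianylium ion 11 (not isolated)
Conditions: TiCl4 (2 equiv), 10 (1.5 equiv), CH2Cl2, −78 to −20 °C; aq. NaHCO3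
Reagents that add atoms: none
Why: Proposed new method: TiCl4 activates the dioxane oxygen next to the axial methyl group and the ketene dithioacetal 10 attacks C3 with SN2-like inversion (C2–C3), which gives the 2-alkyl-1,3-dithian-2-ylium ion 11; on warming this cation alkylates C8a of ring A (C1–C8a) and loss of the arene proton gives the spiro thioketal. The closest known reaction types are the Lewis-acid opening of chiral pentane-2,4-diol acetals by π-nucleophiles such as allylsilanes and silyl enol ethers and the acid-induced cyclisation of ketene dithioacetals onto arenes, and new is only their merger with a ketene dithioacetal as the acetal partner. Ring B closes by a 6-exo-trig Friedel–Crafts attack of the arene on the exocyclic C1=S+ bond. The new stereocentre C3 is controlled by the (4R,6R)-dioxane template, whose invertive opening should give 3R. The step needs closure at C8a and not at C5, which the C5 bromine secures by blocking the position para to the methoxy group, and it needs ring B to resist elimination, which the thioketal at C1 secures because no β-alkoxy ketone is present under the Lewis acid.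

Step 7
Reactants: 12 (2R,4R)-4-{[(3'R)-5'-bromo-8'-methoxy-6'-(3-methylbutyl)-3',4'-dihydro-2'H-spiro[1,3-dithiane-2,1'-naphthalen]-3'-yl]oxy}pentan-2-ol
Product: 13 (4R)-4-{[(3'R)-5'-bromo-8'-methoxy-6'-(3-methylbutyl)-3',4'-dihydro-2'H-spiro[1,3-dithiane-2,1'-naphthalen]-3'-yl]oxy}pentan-2-one
Conditions: SO3·pyridine, DMSO, i-Pr2NEt, CH2Cl2, 0 °C
Reagents that add atoms: none
Why: Parikh–Doering oxidation should convert the secondary alcohol of the auxiliary into a ketone without touching the dithiane sulfur atoms or the aryl bromide.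

Step 8
Reactants: 13 (4R)-4-{[(3'R)-5'-bromo-8'-methoxy-6'-(3-methylbutyl)-3',4'-dihydro-2'H-spiro[1,3-dithiane-2,1'-naphthalen]-3'-yl]oxy}pentan-2-one
Product: 14 (3'R)-5'-bromo-8'-methoxy-6'-(3-methylbutyl)-3',4'-dihydro-2'H-spiro[1,3-dithiane-2,1'-naphthalen]-3'-ol
Conditions: K2CO3, MeOH, 25 °C
Reagents that add atoms: none
Why: base-induced β-elimination (retro-oxa-Michael, E1cB) of the β-alkoxy ketone should release the C3 alcohol and pent-3-en-2-one; the C3–O bond is not broken and C1 is still a thioketal, so ring B cannot eliminate.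

Step 9
Reactants: 14 (3'R)-5'-bromo-8'-methoxy-6'-(3-methylbutyl)-3',4'-dihydro-2'H-spiro[1,3-dithiane-2,1'-naphthalen]-3'-ol; 15 tributyl(1-ethoxyethenyl)stannane
Product: 17 1-[(3'R)-3'-hydroxy-8'-methoxy-6'-(3-methylbutyl)-3',4'-dihydro-2'H-spiro[1,3-dithiane-2,1'-naphthalen]-5'-yl]ethan-1-one, via enol ether 16 (not isolated)
Conditions: Pd(PPh3)4 (5 mol %), CuI (10 mol %), CsF, DMF, 80 °C; then 1 M HCl, THF, 25 °C
Reagents that add atoms: water, O
Why: Stille coupling at the hindered C5 bromide (copper iodide and fluoride speed up transmetalation) followed by mild hydrolysis of the enol ether should give the methyl ketone; the free alcohol and the thioketal tolerate both stages.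

Step 10
Reactants: 17 1-[(3'R)-3'-hydroxy-8'-methoxy-6'-(3-methylbutyl)-3',4'-dihydro-2'H-spiro[1,3-dithiane-2,1'-naphthalen]-5'-yl]ethan-1-one; 18 propanedioyl dichloride
Product: 20 4-hydroxy-6-[(3'R)-3'-hydroxy-8'-methoxy-6'-(3-methylbutyl)-3',4'-dihydro-2'H-spiro[1,3-dithiane-2,1'-naphthalen]-5'-yl]-2H-pyran-2-one, via bis-silyl derivative 19 (not isolated)
Conditions: LiN(SiMe3)2 (2.3 equiv), Me3SiCl, THF, −78 to 0 °C; then 18, Et2O, −78 to 25 °C; dilute HCl work-up
Reagents that add atoms: none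
Why: silyl enol ether–malonyl dichloride pyranone annulation: the kinetic enolate is trapped as its silyl enol ether (the C3 alkoxide as a silyl ether) and C-acylated, the enol oxygen closes on the second acid chloride to give ring C, and aqueous acid removes the silyl ether.

Step 11
Reactants: 20 4-hydroxy-6-[(3'R)-3'-hydroxy-8'-methoxy-6'-(3-methylbutyl)-3',4'-dihydro-2'H-spiro[1,3-dithiane-2,1'-naphthalen]-5'-yl]-2H-pyran-2-one
Product: 21 4-hydroxy-6-[(7R)-7-hydroxy-4-methoxy-2-(3-methylbutyl)-5-oxo-5,6,7,8-tetrahydronaphthalen-1-yl]-2H-pyran-2-one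
Conditions: Hg(ClO4)2·3H2O (2.2 equiv), CaCO3, THF/H2O, 0 °C
Reagents that add atoms: water, O
Why: thiophilic divalent mercury opens the dithiane and water hydrolyses the thionium ion to the C1 ketone, under buffered conditions at 0 °C that should spare the β-hydroxy ketone and the pyranone.

Step 12
Reactants: 21 4-hydroxy-6-[(7R)-7-hydroxy-4-methoxy-2-(3-methylbutyl)-5-oxo-5,6,7,8-tetrahydronaphthalen-1-yl]-2H-pyran-2-one
Product: 22 4-hydroxy-6-[(7R)-4,7-dihydroxy-2-(3-methylbutyl)-5-oxo-5,6,7,8-tetrahydronaphthalen-1-yl]-2H-pyran-2-one (CNP0134824.1)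
Conditions: BCl3 (3 equiv), CH2Cl2, −78 to −20 °C; MeOH, aq. NaHCO3
Reagents that add atoms: none
Why: chelation-assisted aryl methyl ether cleavage, in which BCl3 bridges the C1 carbonyl and the peri methoxy oxygen so that chloride removes the methyl group at low temperature; the C3 stereocentre is not involved.

**Compound list**

1 | 1-bromo-3-iodo-5-methoxybenzene | COc1cc(Br)cc(I)c1 | starting material
2 | (3-methylbutyl)zinc bromide (THF solution) | CC(C)CC[Zn]Br | starting material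
3 | 1-bromo-3-methoxy-5-(3-methylbutyl)benzene | COc1cc(Br)cc(CCC(C)C)c1 | intermediate
4 | (E)-2-(2-ethoxyethenyl)-4,4,5,5-tetramethyl-1,3,2-dioxaborolane | CCO/C=C/B1OC(C)(C)C(C)(C)O1 | starting material
5 | 1-[(E)-2-ethoxyethenyl]-3-methoxy-5-(3-methylbutyl)benzene | CCO/C=C/c1cc(OC)cc(CCC(C)C)c1 | intermediate
6 | (2R,4R)-pentane-2,4-diol | C[C@@H](O)C[C@@H](C)O | starting material
7 | (4R,6R)-2-{[3-methoxy-5-(3-methylbutyl)phenyl]methyl}-4,6-dimethyl-1,3-dioxane | COc1cc(CC2O[C@H](C)C[C@@H](C)O2)cc(CCC(C)C)c1 | intermediate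
8 | (4R,6R)-2-{[2-bromo-5-methoxy-3-(3-methylbutyl)phenyl]methyl}-4,6-dimethyl-1,3-dioxane | COc1cc(CC2O[C@H](C)C[C@@H](C)O2)c(Br)c(CCC(C)C)c1 | intermediate
9 | 2-(trimethylsilyl)-1,3-dithiane | C[Si](C)(C)C1SCCCS1 | starting material
10 | 2-methylidene-1,3-dithiane | C=C1SCCCS1 | intermediate
11 | 2-{(2R)-3-[2-bromo-5-methoxy-3-(3-methylbutyl)phenyl]-2-{[(2R,4R)-4-hydroxypentan-2-yl]oxy}propyl}-1,3-dithian-2-ylium (cation, not isolated) | COc1cc(CCC(C)C)c(Br)c(C[C@@H](O[C@H](C)C[C@@H](C)O)CC2=[S+]CCCS2)c1 | intermediate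
12 | (2R,4R)-4-{[(3'R)-5'-bromo-8'-methoxy-6'-(3-methylbutyl)-3',4'-dihydro-2'H-spiro[1,3-dithiane-2,1'-naphthalen]-3'-yl]oxy}pentan-2-ol | COc1cc(CCC(C)C)c(Br)c2C[C@@H](O[C@H](C)C[C@@H](C)O)CC3(SCCCS3)c12 | intermediate
13 | (4R)-4-{[(3'R)-5'-bromo-8'-methoxy-6'-(3-methylbutyl)-3',4'-dihydro-2'H-spiro[1,3-dithiane-2,1'-naphthalen]-3'-yl]oxy}pentan-2-one | COc1cc(CCC(C)C)c(Br)c2C[C@@H](O[C@H](C)CC(C)=O)CC3(SCCCS3)c12 | intermediate
14 | (3'R)-5'-bromo-8'-methoxy-6'-(3-methylbutyl)-3',4'-dihydro-2'H-spiro[1,3-dithiane-2,1'-naphthalen]-3'-ol | COc1cc(CCC(C)C)c(Br)c2C[C@@H](O)CC3(SCCCS3)c12 | intermediate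
15 | tributyl(1-ethoxyethenyl)stannane | CCOC(=C)[Sn](CCCC)(CCCC)CCCC | starting material
16 | (3'R)-5'-(1-ethoxyethenyl)-8'-methoxy-6'-(3-methylbutyl)-3',4'-dihydro-2'H-spiro[1,3-dithiane-2,1'-naphthalen]-3'-ol (not isolated) | COc1cc(CCC(C)C)c(C(=C)OCC)c2C[C@@H](O)CC3(SCCCS3)c12 | intermediate
17 | 1-[(3'R)-3'-hydroxy-8'-methoxy-6'-(3-methylbutyl)-3',4'-dihydro-2'H-spiro[1,3-dithiane-2,1'-naphthalen]-5'-yl]ethan-1-one | COc1cc(CCC(C)C)c(C(C)=O)c2C[C@@H](O)CC3(SCCCS3)c12 | intermediate
18 | propanedioyl dichloride (malonyl dichloride) | O=C(Cl)CC(=O)Cl | starting material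
19 | trimethyl{[(3'R)-8'-methoxy-6'-(3-methylbutyl)-5'-{1-[(trimethylsilyl)oxy]ethenyl}-3',4'-dihydro-2'H-spiro[1,3-dithiane-2,1'-naphthalen]-3'-yl]oxy}silane (not isolated) | COc1cc(CCC(C)C)c(C(=C)O[Si](C)(C)C)c2C[C@@H](O[Si](C)(C)C)CC3(SCCCS3)c12 | intermediate
20 | 4-hydroxy-6-[(3'R)-3'-hydroxy-8'-methoxy-6'-(3-methylbutyl)-3',4'-dihydro-2'H-spiro[1,3-dithiane-2,1'-naphthalen]-5'-yl]-2H-pyran-2-one | COc1cc(CCC(C)C)c(-c3cc(O)cc(=O)o3)c2C[C@@H](O)CC4(SCCCS4)c12 | intermediate
21 | 4-hydroxy-6-[(7R)-7-hydroxy-4-methoxy-2-(3-methylbutyl)-5-oxo-5,6,7,8-tetrahydronaphthalen-1-yl]-2H-pyran-2-one | COc1cc(CCC(C)C)c(-c3cc(O)cc(=O)o3)c2C[C@@H](O)CC(=O)c12 | intermediate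
22 | 4-hydroxy-6-[(7R)-4,7-dihydroxy-2-(3-methylbutyl)-5-oxo-5,6,7,8-tetrahydronaphthalen-1-yl]-2H-pyran-2-one (CNP0134824.1) | CC(C)CCc1cc(O)c2c(c1-c1cc(O)cc(=O)o1)C[C@@H](O)CC2=O | target

**Total step count:** 12.
**Longest linear sequence:** 11 steps (steps 1–4 and 6–12, from 1 to 22); step 5 prepares the two-carbon partner 10.

**Three steps most likely to fail**

1. Step 6 (Proposed new method). After the acetal opening, the dithianylium ion may lose its C2 proton or sit as a chloride adduct faster than it alkylates the hindered C8a. The acid-sensitive ketene dithioacetal may also oligomerise under TiCl4. The fallback uses known chemistry, sets out from 8 and comes back at 12. Mukaiyama-type opening of 8 with 1-(tert-butyldimethylsilyloxy)-1-methoxyethene and TiCl4 in CH2Cl2 at −78 °C follows the same invertive course on the same template and should give methyl (3R)-4-[2-bromo-5-methoxy-3-(3-methylbutyl)phenyl]-3-{[(2R,4R)-4-hydroxypentan-2-yl]oxy}butanoate F1. Me3Al and propane-1,3-dithiol in CH2Cl2 should convert the ester into the ketene dithioacetal (2R,4R)-4-{[(2R)-1-[2-bromo-5-methoxy-3-(3-methylbutyl)phenyl]-3-(1,3-dithian-2-ylidene)propan-2-yl]oxy}pentan-2-ol F2. Trifluoroacetic acid in CH2Cl2 should then protonate F2 at C2 and close ring B by the known ketene dithioacetal–arene cyclisation, which returns to 12.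

2. Step 10. Acid set free during the annulation may strip the C3 silyl ether, so that the diacid chloride acylates the alcohol, and the hindered silyl enol ether may react sluggishly. The fallback sets out from 14 and comes back at 20, so it replaces steps 9 and 10. Silylation (Et3SiCl, imidazole, DMF) should give triethyl{[(3'R)-5'-bromo-8'-methoxy-6'-(3-methylbutyl)-3',4'-dihydro-2'H-spiro[1,3-dithiane-2,1'-naphthalen]-3'-yl]oxy}silane F3. Bromine–lithium exchange (t-BuLi, THF, −78 °C) and CO2 should give (3'R)-8'-methoxy-6'-(3-methylbutyl)-3'-[(triethylsilyl)oxy]-3',4'-dihydro-2'H-spiro[1,3-dithiane-2,1'-naphthalene]-5'-carboxylic acid F4. Activation with (COCl)2 and catalytic DMF, then acylation of the lithium dienolate of 2,2,6-trimethyl-4H-1,3-dioxin-4-one (LiN(SiMe3)2, THF, −78 °C), should give 6-{2-[(3'R)-8'-methoxy-6'-(3-methylbutyl)-3'-[(triethylsilyl)oxy]-3',4'-dihydro-2'H-spiro[1,3-dithiane-2,1'-naphthalen]-5'-yl]-2-oxoethyl}-2,2-dimethyl-4H-1,3-dioxin-4-one F5. Heating in toluene at 110 °C (acylketene formation and lactonisation onto the ketone enol) and dilute HCl (silyl ether cleavage) should return to 20.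

3. Step 12. Under the Lewis acid the β-hydroxy ketone may lose water, with aromatisation of ring B to a naphthol. The fallback sets out from 17 and comes back at 22. It moves the demethylation to a stage where C1 is still a thioketal. SN2 demethylation with NaSEt in DMF at 110 °C should give 1-[(3'R)-3',8'-dihydroxy-6'-(3-methylbutyl)-3',4'-dihydro-2'H-spiro[1,3-dithiane-2,1'-naphthalen]-5'-yl]ethan-1-one F6. The annulation of step 10, with one further equivalent of LiN(SiMe3)2 and Me3SiCl for the phenol, should give 6-[(3'R)-3',8'-dihydroxy-6'-(3-methylbutyl)-3',4'-dihydro-2'H-spiro[1,3-dithiane-2,1'-naphthalen]-5'-yl]-4-hydroxy-2H-pyran-2-one F7. Hydrolysis of the dithiane as in step 11 (Hg(ClO4)2, CaCO3, THF/H2O, 0 °C) should then give 22 directly.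

**Further compounds**

F1 | step 6 | methyl (3R)-4-[2-bromo-5-methoxy-3-(3-methylbutyl)phenyl]-3-{[(2R,4R)-4-hydroxypentan-2-yl]oxy}butanoate | COc1cc(CCC(C)C)c(Br)c(C[C@@H](O[C@H](C)C[C@@H](C)O)CC(=O)OC)c1
F2 | step 6 | (2R,4R)-4-{[(2R)-1-[2-bromo-5-methoxy-3-(3-methylbutyl)phenyl]-3-(1,3-dithian-2-ylidene)propan-2-yl]oxy}pentan-2-ol | COc1cc(CCC(C)C)c(Br)c(C[C@@H](O[C@H](C)C[C@@H](C)O)C=C2SCCCS2)c1
F3 | step 10 | triethyl{[(3'R)-5'-bromo-8'-methoxy-6'-(3-methylbutyl)-3',4'-dihydro-2'H-spiro[1,3-dithiane-2,1'-naphthalen]-3'-yl]oxy}silane | COc1cc(CCC(C)C)c(Br)c2C[C@@H](O[Si](CC)(CC)CC)CC3(SCCCS3)c12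
F4 | step 10 | (3'R)-8'-methoxy-6'-(3-methylbutyl)-3'-[(triethylsilyl)oxy]-3',4'-dihydro-2'H-spiro[1,3-dithiane-2,1'-naphthalene]-5'-carboxylic acid | COc1cc(CCC(C)C)c(C(=O)O)c2C[C@@H](O[Si](CC)(CC)CC)CC3(SCCCS3)c12
F5 | step 10 | 6-{2-[(3'R)-8'-methoxy-6'-(3-methylbutyl)-3'-[(triethylsilyl)oxy]-3',4'-dihydro-2'H-spiro[1,3-dithiane-2,1'-naphthalen]-5'-yl]-2-oxoethyl}-2,2-dimethyl-4H-1,3-dioxin-4-one | COc1cc(CCC(C)C)c(C(=O)CC3=CC(=O)OC(C)(C)O3)c2C[C@@H](O[Si](CC)(CC)CC)CC4(SCCCS4)c12
F6 | step 12 | 1-[(3'R)-3',8'-dihydroxy-6'-(3-methylbutyl)-3',4'-dihydro-2'H-spiro[1,3-dithiane-2,1'-naphthalen]-5'-yl]ethan-1-one | Oc1cc(CCC(C)C)c(C(C)=O)c2C[C@@H](O)CC3(SCCCS3)c12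
F7 | step 12 | 6-[(3'R)-3',8'-dihydroxy-6'-(3-methylbutyl)-3',4'-dihydro-2'H-spiro[1,3-dithiane-2,1'-naphthalen]-5'-yl]-4-hydroxy-2H-pyran-2-one | Oc1cc(CCC(C)C)c(-c3cc(O)cc(=O)o3)c2C[C@@H](O)CC4(SCCCS4)c12
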